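Everything rests on cutting C3a–C4 of the benzofuran, so that ring A is grown onto a furan instead of being carved out of a phloroglucinol. The feature exploited is C7 of ring A. It sits between C6–OH and C7a–O1 and holds the quaternary carbon of the 1,1-dimethylallyl group. Before ring A exists, C7 is merely an sp3 carbon flanked by a 2-furyl group and a ketone, and an Ireland–Claisen shift installs the group there without regiochemical doubt. The precursor is a racemic 2-furylacetyl-type acyl Meldrum's acid. On thermolysis it loses acetone and CO2, and the released acylketene attacks furan C3 and aromatises to the 7-substituted benzofuran-4,6-diol in one operation.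

Key step: step 4

Remarks on the chemistry (assumptions)
- Ring labels: ring A is the benzene ring of the benzofuran, ring B its furan ring, ring C the pendant arene, and ring D the dihydropyran fused to ring C.
- The target has no stereocentre and no stereogenic double bond. The Ireland–Claisen acid, the acyl Meldrum's acid and the transient dienone are racemates, and their stereocentres vanish when ring A aromatises.
- The acyl Meldrum's acid is drawn as the triketone, although it should exist as its chelated enol.
- Furan C5 is left unblocked, because this C–H becomes benzofuran C2–H, the later metalation site.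
- Silyl ethers rather than acetals protect the benzofuran diol. Two acetal oxygens at C4 and C6 would steer butyllithium to C5. Their acidic removal would also endanger the ortho-prenylphenol and the ortho-(1,1-dimethylallyl)phenol of the target.

Fragment 1 (rings A and B)

Step 1
Reactants: 1 2-furylacetic acid; 2 prenol (3-methylbut-2-en-1-ol)
Product: 3 3-methylbut-2-en-1-yl 2-(furan-2-yl)acetate
Conditions: DCC, DMAP (cat.), CH2Cl2, 0 °C → rt
Reagents that add atoms: none
Why: Steglich esterification joins the acid and the primary allylic alcohol under neutral conditions, which spare the acid-sensitive furan and do not isomerise the prenyl group.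

Step 2
Reactants: 3 3-methylbut-2-en-1-yl 2-(furan-2-yl)acetate
Product: 6 rac-2-(furan-2-yl)-3,3-dimethylpent-4-enoic acid, via silyl ketene acetal 4 (not isolated), via trimethylsilyl ester 5 (not isolated)
Conditions: LiN(iPr)2, THF, −78 °C; Me3SiCl, −78 → 60 °C; then H2O, dilute citric acid work-up
Reagents that add atoms: chlorotrimethylsilane, C[Si](C)(C)Cl (its silyl group is carried by 4 and 5 only and leaves again on work-up)
Why: Ireland–Claisen rearrangement, in which the [3,3]-shift of 4 must form the new C–C bond at the dimethyl-substituted allyl terminus, so the quaternary carbon and the terminal vinyl group follow from connectivity; the single new stereocentre is racemic and is erased in step 4.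

Step 3
Reactants: 6 rac-2-(furan-2-yl)-3,3-dimethylpent-4-enoic acid; 7 Meldrum's acid
Product: 8 rac-5-[2-(furan-2-yl)-3,3-dimethylpent-4-enoyl]-2,2-dimethyl-1,3-dioxane-4,6-dione
Conditions: DCC, DMAP (1.5 equiv), CH2Cl2, 0 °C → rt; cold aq. KHSO4 wash
Reagents that add atoms: none
Why: DMAP-mediated C-acylation of Meldrum's acid by the carbodiimide-activated acid, a standard reaction that also accepts alpha-branched, beta-quaternary acids; the product is obtained as its chelated enol and the stereocentre stays racemic.

Step 4
Reactants: 8 rac-5-[2-(furan-2-yl)-3,3-dimethylpent-4-enoyl]-2,2-dimethyl-1,3-dioxane-4,6-dione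
Product: 12 7-(2-methylbut-3-en-2-yl)benzofuran-4,6-diol, via acylketene 9 (not isolated), via dienylketene enol 10 (not isolated), via 3aH-dienone 11 (not isolated)
Conditions: dry PhMe, reflux (110 °C), Ar, slow addition of 8 over 8 h to a final concentration of about 2 mM
Reagents that add atoms: none
Why: Proposed new method: cycloreversion of 8 with loss of acetone and CO2 gives acylketene 9, whose C–H between furyl and ketone enolises to the (E)-dienylketene 10, the geometry in which the bulky tert-alkyl group lies next to the small OH and furan C3 therefore lies next to the ketene carbon. Ring A then closes by a thermal disrotatory 6π-electrocyclisation across ketene C=C, enol C=C and furan C2=C3 (seen as a polar event, a 6-exo-dig attack of furan C3 on the sp carbon), which forms C3a–C4 and gives dienone 11; a proton shift from C3a to oxygen turns 11 irreversibly into the aromatic diol 12. The closest known reaction types are the 6π closure of dienylketenes in ketene benzannulations, the anhydride-induced cyclisation of 4-(2-furyl)but-3-enoic acids onto furan C3 and the Friedel–Crafts cyclisation of 4-aryl-3-oxobutanoates to naphthalene-1,3-diols, none of which starts from a thermally made 2-furylacetylketene. No stereocentre has to be controlled, since the racemic centre of 8 becomes sp2 C7 and the passing C3a centre of 11 is lost on aromatisation. The selectivity required is closure at furan C3 in preference to acylation of the more nucleophilic free C5 of a second molecule, ketene dimerisation and capture by the phenols of 12: the three-atom tether reaches C3 only, slow addition at high dilution keeps 9 scarce, the neopentyl-like flank slows every bimolecular attack, and aryl beta-keto esters formed by phenol capture revert to 9 at reflux while aromatisation does not revert. The isolated monosubstituted vinyl group is a much poorer partner for the ketene than the furan and should stay a spectator.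

Step 5
Reactants: 12 7-(2-methylbut-3-en-2-yl)benzofuran-4,6-diol
Product: 13 4,6-bis(tert-butyldimethylsilyloxy)-7-(2-methylbut-3-en-2-yl)benzofuran
Conditions: TBSCl (2.5 equiv), imidazole, DMAP (cat.), DMF, rt → 40 °C
Reagents that add atoms: tert-butyldimethylsilyl chloride, CC(C)(C)[Si](C)(C)Cl
Why: Imidazole-promoted O-silylation of phenols, chosen because the bulky non-chelating ethers shield C5–H instead of directing lithium to it and are later removed by fluoride, so neither olefin ever meets acid.

Fragment 2 (rings C and D)

Step 6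
Reactants: 14 phloroglucinol (in excess); 2 prenol
Product: 16 2,2-dimethylchroman-5,7-diol, via 2-prenylphloroglucinol 15 (not isolated)
Conditions: Amberlyst 15, THF, 65 °C
Reagents that add atoms: none
Why: Friedel–Crafts prenylation followed in the same pot by acid-catalysed Markovnikov cycloetherification of 15, a standard one-pot chroman synthesis; the threefold symmetry of 14 removes any regiochemical question and its use in excess holds back a second annulation.

Step 7
Reactants: 16 2,2-dimethylchroman-5,7-diol
Product: 17 5,7-bis(methoxymethoxy)-2,2-dimethylchroman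
Conditions: MOMCl (2.5 equiv), iPr2NEt, CH2Cl2, 0 °C → rt
Reagents that add atoms: chloromethyl methyl ether, COCCl
Why: Base-mediated O-alkylation of both phenols (acetal protection), carried out here only to provide two chelating ortho-directing groups for step 8.

Step 8
Reactants: 17 5,7-bis(methoxymethoxy)-2,2-dimethylchroman; 18 prenyl bromide (1-bromo-3-methylbut-2-ene)
Product: 20 5,7-bis(methoxymethoxy)-2,2-dimethyl-6-(3-methylbut-2-en-1-yl)chroman, via C6 aryllithium 19 (not isolated)
Conditions: n-BuLi, THF, 0 °C → rt; 18, −78 °C → rt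
Reagents that add atoms: n-butyllithium, [Li]CCCC (lithium held by 19 only)
Why: Directed ortho-metalation followed by SN2 allylation, in which C6–H lies between two chelating OMOM groups and is removed in preference to C8–H, whose second neighbour is only the weakly coordinating, hindered ring D ether oxygen, and the aryllithium attacks the primary carbon of 18 to give the linear prenyl group.

Step 9
Reactants: 20 5,7-bis(methoxymethoxy)-2,2-dimethyl-6-(3-methylbut-2-en-1-yl)chroman
Product: 21 2,2-dimethyl-6-(3-methylbut-2-en-1-yl)chroman-5,7-diol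
Conditions: aq. HCl (3 M)–MeOH, rt
Reagents that add atoms: none
Why: Acid-catalysed transacetalisation (MOM cleavage) in methanol at room temperature, conditions routinely survived by ortho-prenylphenols because cycloetherification of the prenyl group needs stronger acid or heat.

Step 10
Reactants: 21 2,2-dimethyl-6-(3-methylbut-2-en-1-yl)chroman-5,7-diol
Product: 22 2,2-dimethyl-6-(3-methylbut-2-en-1-yl)-7-(triisopropylsilyloxy)chroman-5-ol
Conditions: TIPSCl (1.0 equiv), imidazole, DMF, 0 °C
Reagents that add atoms: triisopropylsilyl chloride, CC(C)[Si](Cl)(C(C)C)C(C)C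
Why: Sterically governed monosilylation of a diol, in which the C7 hydroxyl has an open ortho position (C8–H) whereas the C5 hydroxyl is walled in by C4–H2 of ring D and the C6 prenyl group, so one equivalent of the very bulky TIPSCl should react at O7 only.

Step 11
Reactants: 22 2,2-dimethyl-6-(3-methylbut-2-en-1-yl)-7-(triisopropylsilyloxy)chroman-5-ol
Product: 23 2,2-dimethyl-6-(3-methylbut-2-en-1-yl)-7-(triisopropylsilyloxy)chroman-5-yl trifluoromethanesulfonate
Conditions: Tf2O, pyridine, CH2Cl2, 0 °C
Reagents that add atoms: trifluoromethanesulfonic anhydride, O=S(=O)(OS(=O)(=O)C(F)(F)F)C(F)(F)F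
Why: O-Triflation of a phenol with Tf2O/pyridine, which works on 2,6-dialkylphenols and leaves trisubstituted alkenes and aryl silyl ethers alone at 0 °C.

Union and deprotection

Step 12
Reactants: 13 4,6-bis(tert-butyldimethylsilyloxy)-7-(2-methylbut-3-en-2-yl)benzofuran (1.3 equiv); 23 ring C triflate
Product: 26 tris-silyl ether of artopetelin C (4,6-bis-TBS on ring A, TIPS on ring C), via 2-lithiobenzofuran 24 (not isolated), via benzofuran-2-ylzinc chloride 25 (not isolated)
Conditions: 13, n-BuLi, THF, −78 °C; ZnCl2, −78 °C → rt; 23, Pd2(dba)3 (2.5 mol %), RuPhos (10 mol %), THF, 65 °C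
Reagents that add atoms: n-butyllithium, [Li]CCCC (lithium held by 24 only); zinc chloride, Cl[Zn]Cl (ZnCl held by 25 only)
Why: Negishi coupling, in which benzofuran C2–H is the most acidic C–H of 13, a bulky electron-rich biarylphosphine on zerovalent palladium is the established answer to di-ortho-substituted aryl sulfonates, and the flat five-membered zinc partner adds little further crowding.

Step 13
Reactants: 26 tris-silyl ether of artopetelin C
Product: 27 artopetelin C
Conditions: Bu4NF (3.3 equiv), AcOH (3.3 equiv), THF, 0 °C, Ar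
Reagents that add atoms: none
Why: Fluoride-induced cleavage of aryl silyl ethers, buffered with acetic acid so that the phenoxides are protonated at once, while nothing present is acidic enough to cyclise the ortho-prenyl or ortho-(1,1-dimethylallyl) phenols.

Compound list
1 | 2-furylacetic acid | OC(=O)Cc1ccco1 | starting material
2 | prenol (3-methylbut-2-en-1-ol) | CC(C)=CCO | starting material
3 | 3-methylbut-2-en-1-yl 2-(furan-2-yl)acetate | CC(C)=CCOC(=O)Cc1ccco1 | intermediate
4 | silyl ketene acetal, 2-[2-(prenyloxy)-2-(trimethylsilyloxy)ethenyl]furan (either geometry, without consequence) | CC(C)=CCOC(O[Si](C)(C)C)=Cc1ccco1 | intermediate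
5 | trimethylsilyl 2-(furan-2-yl)-3,3-dimethylpent-4-enoate (racemic) | C=CC(C)(C)C(c1ccco1)C(=O)O[Si](C)(C)C | intermediate
6 | rac-2-(furan-2-yl)-3,3-dimethylpent-4-enoic acid | C=CC(C)(C)C(c1ccco1)C(=O)O | intermediate
7 | Meldrum's acid | CC1(C)OC(=O)CC(=O)O1 | starting material
8 | rac-5-[2-(furan-2-yl)-3,3-dimethylpent-4-enoyl]-2,2-dimethyl-1,3-dioxane-4,6-dione | CC1(C)OC(=O)C(C(=O)C(c2ccco2)C(C)(C)C=C)C(=O)O1 | intermediate
9 | rac-4-(furan-2-yl)-5,5-dimethylhepta-1,6-diene-1,3-dione (acylketene) | C=CC(C)(C)C(c1ccco1)C(=O)C=C=O | intermediate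
10 | (E)-4-(furan-2-yl)-3-hydroxy-5,5-dimethylhepta-1,3,6-trien-1-one (dienylketene) | C=CC(C)(C)/C(c1ccco1)=C(\O)C=C=O | intermediate
11 | rac-6-hydroxy-7-(2-methylbut-3-en-2-yl)benzofuran-4(3aH)-one | C=CC(C)(C)C1=C2OC=CC2C(=O)C=C1O | intermediate
12 | 7-(2-methylbut-3-en-2-yl)benzofuran-4,6-diol | C=CC(C)(C)c1c(O)cc(O)c2ccoc12 | intermediate
13 | 4,6-bis(tert-butyldimethylsilyloxy)-7-(2-methylbut-3-en-2-yl)benzofuran | C=CC(C)(C)c1c(O[Si](C)(C)C(C)(C)C)cc(O[Si](C)(C)C(C)(C)C)c2ccoc12 | intermediate
14 | phloroglucinol | Oc1cc(O)cc(O)c1 | starting material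
15 | 2-(3-methylbut-2-en-1-yl)benzene-1,3,5-triol | CC(C)=CCc1c(O)cc(O)cc1O | intermediate
16 | 2,2-dimethylchroman-5,7-diol | CC1(C)CCc2c(O)cc(O)cc2O1 | intermediate
17 | 5,7-bis(methoxymethoxy)-2,2-dimethylchroman | CC1(C)CCc2c(OCOC)cc(OCOC)cc2O1 | intermediate
18 | prenyl bromide (1-bromo-3-methylbut-2-ene) | CC(C)=CCBr | starting material
19 | [5,7-bis(methoxymethoxy)-2,2-dimethylchroman-6-yl]lithium | CC1(C)CCc2c(OCOC)c([Li])c(OCOC)cc2O1 | intermediate
20 | 5,7-bis(methoxymethoxy)-2,2-dimethyl-6-(3-methylbut-2-en-1-yl)chroman | CC1(C)CCc2c(OCOC)c(CC=C(C)C)c(OCOC)cc2O1 | intermediate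
21 | 2,2-dimethyl-6-(3-methylbut-2-en-1-yl)chroman-5,7-diol | CC1(C)CCc2c(O)c(CC=C(C)C)c(O)cc2O1 | intermediate
22 | 2,2-dimethyl-6-(3-methylbut-2-en-1-yl)-7-(triisopropylsilyloxy)chroman-5-ol | CC1(C)CCc2c(O)c(CC=C(C)C)c(O[Si](C(C)C)(C(C)C)C(C)C)cc2O1 | intermediate
23 | 2,2-dimethyl-6-(3-methylbut-2-en-1-yl)-7-(triisopropylsilyloxy)chroman-5-yl trifluoromethanesulfonate | CC1(C)CCc2c(OS(=O)(=O)C(F)(F)F)c(CC=C(C)C)c(O[Si](C(C)C)(C(C)C)C(C)C)cc2O1 | intermediate
24 | [4,6-bis(tert-butyldimethylsilyloxy)-7-(2-methylbut-3-en-2-yl)benzofuran-2-yl]lithium | [Li]c1cc2c(O[Si](C)(C)C(C)(C)C)cc(O[Si](C)(C)C(C)(C)C)c(C(C)(C)C=C)c2o1 | intermediate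
25 | [4,6-bis(tert-butyldimethylsilyloxy)-7-(2-methylbut-3-en-2-yl)benzofuran-2-yl]zinc chloride | Cl[Zn]c1cc2c(O[Si](C)(C)C(C)(C)C)cc(O[Si](C)(C)C(C)(C)C)c(C(C)(C)C=C)c2o1 | intermediate
26 | 5-[4,6-bis(tert-butyldimethylsilyloxy)-7-(2-methylbut-3-en-2-yl)benzofuran-2-yl]-2,2-dimethyl-6-(3-methylbut-2-en-1-yl)-7-(triisopropylsilyloxy)chroman | C=CC(C)(C)c1c(O[Si](C)(C)C(C)(C)C)cc(O[Si](C)(C)C(C)(C)C)c2cc(-c3c(CC=C(C)C)c(O[Si](C(C)C)(C(C)C)C(C)C)cc4c3CCC(C)(C)O4)oc12 | intermediate
27 | artopetelin C | C=CC(C)(C)c1c(O)cc(O)c2cc(-c3c(CC=C(C)C)c(O)cc4c3CCC(C)(C)O4)oc12 | target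

Total step count: 13 (steps 1–5 for fragment 1, steps 6–11 for fragment 2, steps 12–13 for union and deprotection).
Longest linear sequence: 8 steps (steps 6–13).

Steps most likely to fail

Step 4. Bimolecular consumption of the acylketene may outrun closure at the less nucleophilic beta position of the furan. The competing processes are dimerisation, acylation of the free furan C5 of a second molecule, and capture by the product phenols.

The fallback uses known chemistry. It takes ring A from phloroglucinol and builds ring B on it. It sets out from 14 and comes back at 13.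
- Friedel–Crafts acylation of 14 with chloroacetyl chloride and AlCl3 gives 2-chloro-1-(2,4,6-trihydroxyphenyl)ethan-1-one F1.
- NaOAc in hot ethanol closes it to 4,6-dihydroxybenzofuran-3(2H)-one F2.
- The C4 hydroxyl is tied up in a hydrogen bond to the ketone. K2CO3 and prenyl bromide 18 therefore alkylate only O6, giving 4-hydroxy-6-(prenyloxy)benzofuran-3(2H)-one F3.
- TBSCl/imidazole then gives 4-(tert-butyldimethylsilyloxy)-6-(prenyloxy)benzofuran-3(2H)-one F4.
- NaBH4 reduction leads to the racemic 2,3-dihydrobenzofuran-3-ol F5. Loss of water on mild acid work-up gives 4-(tert-butyldimethylsilyloxy)-6-(prenyloxy)benzofuran F6.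
- Aromatic Claisen rearrangement (N,N-diethylaniline, about 190 °C) transfers the allyl unit with inversion to C7, giving 4-(tert-butyldimethylsilyloxy)-7-(2-methylbut-3-en-2-yl)benzofuran-6-ol F7.
- TBSCl/imidazole then returns to 13.

The price is that C5 competes with C7 in the rearrangement, which is the ambiguity the main route avoids.

Step 12. Coupling at the di-ortho-substituted triflate may be sluggish, so that protodemetalation and homocoupling of the heteroarylzinc reagent consume the benzofuran partner first.

The fallback exchanges the roles of the two partners. It sets out from 13 and 23 and comes back at 26.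
- 13 is lithiated as before (24) and quenched with I2 to give 4,6-bis(tert-butyldimethylsilyloxy)-2-iodo-7-(2-methylbut-3-en-2-yl)benzofuran F8.
- 23 is converted by Miyaura borylation (B2pin2, KOAc, Pd(OAc)2, SPhos, dioxane, 90 °C) into the ring C pinacol boronate F9, which is storable and can be purified and used in excess.
- Suzuki–Miyaura coupling of F8 with F9 (Pd(OAc)2, SPhos, K3PO4, toluene–H2O, 80 °C) gives 26.
- In the bond-forming event, oxidative addition now occurs at the unhindered and reactive C2–I bond.

Step 10. Discrimination between the two phenols may be incomplete, so that silylation at O5 and double silylation erode the material.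

The fallback differentiates by selective unmasking instead of selective masking. It sets out from 21 and comes back at 23.
- Excess Tf2O/pyridine gives the chroman-5,7-diyl bis(trifluoromethanesulfonate) F10.
- One equivalent of Et4NOH in dioxane at room temperature is a known mild reagent for S–O cleavage of aryl triflates. It should attack the exposed C7 sulfonate and spare the one buried between C4–H2 and the prenyl group. This gives 7-hydroxy-2,2-dimethyl-6-(3-methylbut-2-en-1-yl)chroman-5-yl trifluoromethanesulfonate F11.
- TIPSCl/imidazole then gives 23.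

Further compounds
F1 | step 4 | 2-chloro-1-(2,4,6-trihydroxyphenyl)ethan-1-one | O=C(CCl)c1c(O)cc(O)cc1O
F2 | step 4 | 4,6-dihydroxybenzofuran-3(2H)-one | O=C1COc2cc(O)cc(O)c12
F3 | step 4 | 4-hydroxy-6-[(3-methylbut-2-en-1-yl)oxy]benzofuran-3(2H)-one | CC(C)=CCOc1cc(O)c2C(=O)COc2c1
F4 | step 4 | 4-(tert-butyldimethylsilyloxy)-6-[(3-methylbut-2-en-1-yl)oxy]benzofuran-3(2H)-one | CC(C)=CCOc1cc(O[Si](C)(C)C(C)(C)C)c2C(=O)COc2c1
F5 | step 4 | rac-4-(tert-butyldimethylsilyloxy)-6-[(3-methylbut-2-en-1-yl)oxy]-2,3-dihydrobenzofuran-3-ol | CC(C)=CCOc1cc(O[Si](C)(C)C(C)(C)C)c2C(O)COc2c1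
F6 | step 4 | 4-(tert-butyldimethylsilyloxy)-6-[(3-methylbut-2-en-1-yl)oxy]benzofuran | CC(C)=CCOc1cc(O[Si](C)(C)C(C)(C)C)c2ccoc2c1
F7 | step 4 | 4-(tert-butyldimethylsilyloxy)-7-(2-methylbut-3-en-2-yl)benzofuran-6-ol | C=CC(C)(C)c1c(O)cc(O[Si](C)(C)C(C)(C)C)c2ccoc12
F8 | step 12 | 4,6-bis(tert-butyldimethylsilyloxy)-2-iodo-7-(2-methylbut-3-en-2-yl)benzofuran | C=CC(C)(C)c1c(O[Si](C)(C)C(C)(C)C)cc(O[Si](C)(C)C(C)(C)C)c2cc(I)oc12
F9 | step 12 | 2-[2,2-dimethyl-6-(3-methylbut-2-en-1-yl)-7-(triisopropylsilyloxy)chroman-5-yl]-4,4,5,5-tetramethyl-1,3,2-dioxaborolane | CC1(C)CCc2c(B3OC(C)(C)C(C)(C)O3)c(CC=C(C)C)c(O[Si](C(C)C)(C(C)C)C(C)C)cc2O1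
F10 | step 10 | 2,2-dimethyl-6-(3-methylbut-2-en-1-yl)chroman-5,7-diyl bis(trifluoromethanesulfonate) | CC1(C)CCc2c(OS(=O)(=O)C(F)(F)F)c(CC=C(C)C)c(OS(=O)(=O)C(F)(F)F)cc2O1
F11 | step 10 | 7-hydroxy-2,2-dimethyl-6-(3-methylbut-2-en-1-yl)chroman-5-yl trifluoromethanesulfonate | CC1(C)CCc2c(OS(=O)(=O)C(F)(F)F)c(CC=C(C)C)c(O)cc2O1
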